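**Plan**

1. Retrosynthesis: the C3=C4 double bond of the 2H-chromene is first taken back to the chroman, so that no oxidisable alkene is present earlier. The chromone C3–aryl bond (to chroman C6) and the O1–C2 bond of the pyranone are then cut together by a retro 2,3-aryl shift to a 2'-hydroxychalcone. The chalcone Cα=Cβ bond is cut by retro-aldol, and the dimethylpyran ring is cut at O1–C2 and C4–C4a back to vanillin and a C5 propargyl unit.
2. Forward: the dimethylpyran ring on the B ring is made first (propargyl Claisen cascade, then saturation). The C6–C3–C6 chain is joined by a Claisen–Schmidt condensation. A biomimetic oxidative aryl shift moves the B ring from Cβ to Cα and the acid stage closes the pyranone ring. DDQ restores the chromene last.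
3. Enabling feature: the migrating carbon (chroman C6, the future C1') is para to the pyran oxygen O1 on C8a, which stabilises the bridged phenonium ion. The 3-aryl-2-H chromone is the 1,2-shifted flavonoid skeleton that isoflavone synthase makes from a flavanone.
4. Stereochemistry: the target has no stereocentre. The E geometry of the chalcone and the racemic centre of the rearranged acetal are both erased.

Key step: step 6

**Step 1**
Reactants: 1 vanillin (4-hydroxy-3-methoxybenzaldehyde); 2 3-chloro-3-methylbut-1-yne
Product: 3 3-methoxy-4-[(2-methylbut-3-yn-2-yl)oxy]benzaldehyde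
Conditions: K2CO3, KI, CuI (cat.), DMF, 65 °C
Reagents that add atoms: none
Why: Copper-assisted Williamson-type O-alkylation of the phenoxide by the tertiary propargylic chloride is the standard entry to aryl 1,1-dimethylpropargyl ethers and is not disturbed by the aldehyde.

**Step 2**
Reactants: 3 3-methoxy-4-[(2-methylbut-3-yn-2-yl)oxy]benzaldehyde
Product: 6 8-methoxy-2,2-dimethyl-2H-chromene-6-carbaldehyde, via o-allenylphenol 4 (not isolated), via o-quinone methide 5 (not isolated)
Conditions: PhNEt2, 190 °C
Reagents that add atoms: none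
Why: Aromatic propargyl Claisen rearrangement to the only free ortho carbon, enolisation to 4, a [1,5]-hydrogen shift to 5 and oxa-6π electrocyclisation should give the 2,2-dimethylchromene as a single regioisomer, because the other ortho position carries the methoxy group.

**Step 3**
Reactants: 6 8-methoxy-2,2-dimethyl-2H-chromene-6-carbaldehyde
Product: 7 8-methoxy-2,2-dimethyl-3,4-dihydro-2H-chromene-6-carbaldehyde (the chroman aldehyde)
Conditions: H2 (1 atm), 5% Pd/C, Ph2S (cat.), EtOAc, rt
Reagents that add atoms: none
Why: Catalytic hydrogenation of the cis-disubstituted styrenic C3=C4 bond on sulfide-moderated Pd/C should be much faster than reduction of the aryl aldehyde, and it removes the one group that would not survive the Tl(III) oxidant of step 6.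

**Step 4**
Reactants: 8 2,4-dihydroxyacetophenone
Product: 9 1-[2-hydroxy-4-(methoxymethoxy)phenyl]ethan-1-one
Conditions: MOMCl, K2CO3, acetone, 0 °C to rt
Reagents that add atoms: chloromethyl methyl ether (MOMCl), COCCl
Why: Williamson-type alkylation should occur only at the 4-hydroxyl, because the 2-hydroxyl is held in a hydrogen bond to the acetyl carbonyl (regioselective protection of resacetophenone).

**Step 5**
Reactants: 9 1-[2-hydroxy-4-(methoxymethoxy)phenyl]ethan-1-one; 7 8-methoxy-2,2-dimethyl-3,4-dihydro-2H-chromene-6-carbaldehyde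
Product: 10 (E)-1-[2-hydroxy-4-(methoxymethoxy)phenyl]-3-(8-methoxy-2,2-dimethyl-3,4-dihydro-2H-chromen-6-yl)prop-2-en-1-one
Conditions: KOH (50% aq.), EtOH, rt; then AcOH to pH 6
Reagents that add atoms: none
Why: Claisen–Schmidt (crossed aldol) condensation of the methyl ketone enolate with the non-enolisable aldehyde, followed by E1cB dehydration under thermodynamic control, should give only the E-enone, and the MOM ether and the chroman are stable to hydroxide.

**Step 6**
Reactants: 10 (E)-1-[2-hydroxy-4-(methoxymethoxy)phenyl]-3-(8-methoxy-2,2-dimethyl-3,4-dihydro-2H-chromen-6-yl)prop-2-en-1-one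
Product: 12 7-hydroxy-3-(8-methoxy-2,2-dimethyl-3,4-dihydro-2H-chromen-6-yl)-4H-chromen-4-one, via dimethyl acetal 11 (not isolated)
Conditions: Tl(NO3)3·3H2O (1.2 equiv), MeOH/HC(OMe)3, rt; filter off TlNO3; then 10% aq. HCl, 60 °C
Reagents that add atoms: none
Why: Tl(III) adds to the enone C=C of 10 together with methanol (methoxythallation, MeO on the benzylic Cβ and Tl on Cα), and heterolysis of the weak C–Tl bond (Tl(III) to Tl(I)) is assisted by a 1,2-shift of the chroman-6-yl ring from Cβ to Cα through a bridged phenonium ion, which makes the future C3–C1' bond and leaves a methoxy-stabilised cation at Cβ that methanol traps as acetal 11. The closest known reaction type is the thallium(III) nitrate oxidative rearrangement of 2'-hydroxychalcones to isoflavones, the laboratory counterpart of the 2,3-aryl shift carried out by isoflavone synthase on a flavanone. On acidification the acetal ionises to an oxocarbenium ion at the future C2, the 2'-hydroxyl adds to it in a 6-exo-trig closure (O1–C2 bond of the pyranone ring), and loss of methanol gives the C2=C3 double bond, while the same acid removes the MOM group. No stereocentre remains, because the Cα centre of 11 is formed as a racemate and becomes sp2. The step needs aryl migration in preference to aurone formation (attack of the 2'-hydroxyl on the thallated enone) and in preference to any other oxidation; the first is secured by the pyran oxygen O1 para to the migrating carbon, the second by the chroman oxidation level, which leaves no electron-rich alkene for oxythallation.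

**Step 7**
Reactants: 12 7-hydroxy-3-(8-methoxy-2,2-dimethyl-3,4-dihydro-2H-chromen-6-yl)-4H-chromen-4-one
Product: 13 7-hydroxy-3-(8-methoxy-2,2-dimethyl-2H-chromen-6-yl)-4H-chromen-4-one (CNP0202267.0)
Conditions: DDQ (1.5–2 equiv), 1,4-dioxane, reflux
Reagents that add atoms: none
Why: DDQ dehydrogenation of a 2,2-dimethylchroman should proceed by hydride abstraction from the benzylic C4 (cation stabilised by O1 through C8a) and proton loss from C3, C2 being quaternary so that only the C3=C4 alkene can form, while the 7-hydroxyl on the electron-poor chromone ring is not oxidised.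

**Compound list**

1 | vanillin (4-hydroxy-3-methoxybenzaldehyde) | COc1cc(C=O)ccc1O | starting material
2 | 3-chloro-3-methylbut-1-yne | C#CC(C)(C)Cl | starting material
3 | 3-methoxy-4-[(2-methylbut-3-yn-2-yl)oxy]benzaldehyde | COc1cc(C=O)ccc1OC(C)(C)C#C | intermediate
4 | 4-hydroxy-3-methoxy-5-(3-methylbuta-1,2-dien-1-yl)benzaldehyde (o-allenylphenol) | COc1cc(C=O)cc(C=C=C(C)C)c1O | intermediate
5 | (Z)-5-methoxy-3-(3-methylbut-2-en-1-ylidene)-4-oxocyclohexa-1,5-diene-1-carbaldehyde (o-quinone methide) | COC1=CC(C=O)=C/C(=C/C=C(C)C)C1=O | intermediate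
6 | 8-methoxy-2,2-dimethyl-2H-chromene-6-carbaldehyde | COc1cc(C=O)cc2c1OC(C)(C)C=C2 | intermediate
7 | 8-methoxy-2,2-dimethyl-3,4-dihydro-2H-chromene-6-carbaldehyde | COc1cc(C=O)cc2c1OC(C)(C)CC2 | intermediate
8 | 2,4-dihydroxyacetophenone | CC(=O)c1ccc(O)cc1O | starting material
9 | 1-[2-hydroxy-4-(methoxymethoxy)phenyl]ethan-1-one | CC(=O)c1ccc(OCOC)cc1O | intermediate
10 | (E)-1-[2-hydroxy-4-(methoxymethoxy)phenyl]-3-(8-methoxy-2,2-dimethyl-3,4-dihydro-2H-chromen-6-yl)prop-2-en-1-one | COCOc1ccc(C(=O)/C=C/c2cc(OC)c3OC(C)(C)CCc3c2)c(O)c1 | intermediate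
11 | 1-[2-hydroxy-4-(methoxymethoxy)phenyl]-3,3-dimethoxy-2-(8-methoxy-2,2-dimethyl-3,4-dihydro-2H-chromen-6-yl)propan-1-one (racemic) | COCOc1ccc(C(=O)C(C(OC)OC)c2cc(OC)c3OC(C)(C)CCc3c2)c(O)c1 | intermediate
12 | 7-hydroxy-3-(8-methoxy-2,2-dimethyl-3,4-dihydro-2H-chromen-6-yl)-4H-chromen-4-one | COc1cc(-c2coc3cc(O)ccc3c2=O)cc2c1OC(C)(C)CC2 | intermediate
13 | 7-hydroxy-3-(8-methoxy-2,2-dimethyl-2H-chromen-6-yl)-4H-chromen-4-one | COc1cc(-c2coc3cc(O)ccc3c2=O)cc2c1OC(C)(C)C=C2 | target

**Step count and risks**

Total step count: 7. Longest linear sequence: 6 steps (steps 1, 2, 3, 5, 6, 7 from vanillin); step 4 is a one-step side branch.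

Steps most likely to fail:

1. Step 7 (DDQ dehydrogenation). Hydride abstraction from C4 may be slow, because only O1 and no second donor para to C4a supports the benzylic cation; forcing conditions may then lead to over-oxidation or to adducts of the quinone with the free phenol. The fallback sets out from 12 and replaces hydride abstraction by radical bromination and elimination. Acetylation (Ac2O, pyridine) should give 7-acetoxy-3-(8-methoxy-2,2-dimethyl-3,4-dihydro-2H-chromen-6-yl)-4H-chromen-4-one F1, in which the ring that carried the phenol is protected against electrophilic bromination. Wohl–Ziegler bromination (NBS, AIBN, PhCF3, reflux) should then give the racemic benzylic bromide 7-acetoxy-3-(4-bromo-8-methoxy-2,2-dimethyl-3,4-dihydro-2H-chromen-6-yl)-4H-chromen-4-one F2. Dehydrobromination with DBU in toluene at 80 °C should give 7-acetoxy-3-(8-methoxy-2,2-dimethyl-2H-chromen-6-yl)-4H-chromen-4-one F3, and methanolysis of the acetate (K2CO3, MeOH, rt) comes back to the route at 13.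

2. Step 6 (oxidative aryl shift). The free 2'-hydroxyl may attack the thallated enone before the aryl group migrates (aurone formation), or the migration may stay incomplete. The fallback sets out from 10 and ties up the phenol first. Base-mediated oxa-Michael cyclisation (NaOAc, EtOH, reflux, unreacted chalcone recycled) should give the racemic flavanone 7-(methoxymethoxy)-2-(8-methoxy-2,2-dimethyl-3,4-dihydro-2H-chromen-6-yl)-2,3-dihydro-4H-chromen-4-one F4. Its enol should react with [hydroxy(tosyloxy)iodo]benzene in MeCN at reflux at C3, and the 2,3-aryl shift with loss of iodobenzene (a known hypervalent-iodine flavanone-to-isoflavone rearrangement) should give 7-(methoxymethoxy)-3-(8-methoxy-2,2-dimethyl-3,4-dihydro-2H-chromen-6-yl)-4H-chromen-4-one F5. Any MOM loss at this stage is harmless, and HCl in MeOH at 50 °C comes back to the route at 12.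

3. Step 3 (hydrogenation). Reduction of the formyl group (to the benzyl alcohol or further) may accompany saturation of the alkene. The fallback sets out from 6 and masks the aldehyde. Acetalisation (ethylene glycol, PPTS, toluene, Dean–Stark) should give 2-(8-methoxy-2,2-dimethyl-2H-chromen-6-yl)-1,3-dioxolane F6. Hydrogenation (H2, Pd/C, EtOAc, trace Et3N) should then give 2-(8-methoxy-2,2-dimethyl-3,4-dihydro-2H-chromen-6-yl)-1,3-dioxolane F7, and hydrolysis (1 M HCl, THF, rt) comes back to the route at 7.

**Further compounds**

F1 | step 7 | 7-acetoxy-3-(8-methoxy-2,2-dimethyl-3,4-dihydro-2H-chromen-6-yl)-4H-chromen-4-one | CC(=O)Oc1ccc2c(c1)occ(-c1cc(OC)c3OC(C)(C)CCc3c1)c2=O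
F2 | step 7 | 7-acetoxy-3-(4-bromo-8-methoxy-2,2-dimethyl-3,4-dihydro-2H-chromen-6-yl)-4H-chromen-4-one (racemic) | CC(=O)Oc1ccc2c(c1)occ(-c1cc(OC)c3OC(C)(C)CC(Br)c3c1)c2=O
F3 | step 7 | 7-acetoxy-3-(8-methoxy-2,2-dimethyl-2H-chromen-6-yl)-4H-chromen-4-one | CC(=O)Oc1ccc2c(c1)occ(-c1cc(OC)c3OC(C)(C)C=Cc3c1)c2=O
F4 | step 6 | 7-(methoxymethoxy)-2-(8-methoxy-2,2-dimethyl-3,4-dihydro-2H-chromen-6-yl)-2,3-dihydro-4H-chromen-4-one (racemic) | COCOc1ccc2C(=O)CC(c3cc(OC)c4OC(C)(C)CCc4c3)Oc2c1
F5 | step 6 | 7-(methoxymethoxy)-3-(8-methoxy-2,2-dimethyl-3,4-dihydro-2H-chromen-6-yl)-4H-chromen-4-one | COCOc1ccc2c(c1)occ(-c1cc(OC)c3OC(C)(C)CCc3c1)c2=O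
F6 | step 3 | 2-(8-methoxy-2,2-dimethyl-2H-chromen-6-yl)-1,3-dioxolane | COc1cc(C3OCCO3)cc2c1OC(C)(C)C=C2
F7 | step 3 | 2-(8-methoxy-2,2-dimethyl-3,4-dihydro-2H-chromen-6-yl)-1,3-dioxolane | COc1cc(C3OCCO3)cc2c1OC(C)(C)CC2
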